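**Retrosynthetic overview** (labdane numbering: ring A = C1–C5/C10, ring B = C5–C10, side chain C11–C16, formyl C17, hydroxymethyls C18/C19, methyl C20)
1. The strategy rests on ring B carrying the adjacent, cis-related C9 (side chain) and quaternary C10 (methyl) next to the trans C5/C10 fusion, while the gem-bis(hydroxymethyl) C4 of ring A is no stereocentre; C9=C10 is read as an (E)-β-methyl enal and C5–C8 as a diene hung on C4.
2. Late disconnections: C8 epimerisation (axial to equatorial CHO), C12–C13 (B-alkyl Suzuki–Miyaura coupling with 3-bromofuran-2(5H)-one, which brings in the lactone ring intact) and C11=C12 (Wittig).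
3. Key disconnection: C5–C10 and C8–C9 by an intramolecular Diels–Alder reaction of an achiral (2E,7E,9E)-trienal, which sets C5, C8, C9 and C10 in one event.
4. Trienal: C4 and its three one-carbon arms from triethyl methanetricarboxylate; C1–C3, C9, C10, C20 from pent-4-yn-1-ol (carboalumination fixes the E alkene as a vinyl iodide, formylated last to give C11); C5–C8 and C17 from triethyl 4-phosphonocrotonate.
5. Ring order: rings A and B together (step 10), then the preformed butenolide ring is attached (step 13).

Key step: step 10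

Assumption 1: the catalyst antipode named in step 10 is the one expected to expose the Re face of C9; this sense is to be confirmed in the first run, and the mirror-image catalyst is equally accessible.
Assumption 2: 3-bromofuran-2(5H)-one is taken as purchasable (otherwise one step from furan-2(5H)-one by bromination and dehydrobromination).

**Route**

Step 1
Reactants: 1 pent-4-yn-1-ol
Product: 3 (E)-5-iodo-4-methylpent-4-en-1-ol, via alkenylalane 2 (not isolated)
Conditions: Me3Al (3 equiv), Cp2ZrCl2 (0.25 equiv), CH2Cl2, 0 °C → rt; then I2, THF, −30 → 0 °C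
Reagents that add atoms: trimethylaluminium, C[Al](C)C; iodine, II
Why: Zirconium-catalysed Negishi carboalumination adds methyl and aluminium syn across the terminal alkyne (aluminium at the terminus), and iodinolysis with retention should give the (E)-vinyl iodide that fixes the later C9=C10 geometry (C20 cis to C11).

Step 2
Reactants: 3 (E)-5-iodo-4-methylpent-4-en-1-ol; 4 triethyl methanetricarboxylate
Product: 5 triethyl (E)-6-iodo-5-methylhex-5-ene-1,1,1-tricarboxylate
Conditions: PPh3, DIAD, THF, 0 °C → rt
Reagents that add atoms: none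
Why: The triester (pKa about 8) is acidic enough to act as carbon pronucleophile in a Mitsunobu alkylation of the unhindered primary alcohol, which forms the C3–C4 bond without a separate halide step.

Step 3
Reactants: 5 triethyl (E)-6-iodo-5-methylhex-5-ene-1,1,1-tricarboxylate
Product: 6 2-(hydroxymethyl)-2-[(E)-5-iodo-4-methylpent-4-enyl]propane-1,3-diol
Conditions: LiAlH4, THF, 0 °C
Reagents that add atoms: none
Why: Hydride reduction of the three geminal esters should give the tris(hydroxymethyl) carbon C4 (C18, C19 and the future C5), the trisubstituted vinyl iodide being inert to LiAlH4 at 0 °C.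

Step 4
Reactants: 6 2-(hydroxymethyl)-2-[(E)-5-iodo-4-methylpent-4-enyl]propane-1,3-diol
Product: 7 {5-[(E)-5-iodo-4-methylpent-4-enyl]-2,2-dimethyl-1,3-dioxan-5-yl}methanol
Conditions: 2,2-dimethoxypropane, PPTS (cat.), acetone, rt
Reagents that add atoms: 2,2-dimethoxypropane, COC(C)(C)OC
Why: Acid-catalysed transketalisation closes the six-membered acetonide on two of the three equivalent hydroxymethyl arms, so exactly one primary hydroxyl remains and no selectivity is required.

Step 5
Reactants: 7 {5-[(E)-5-iodo-4-methylpent-4-enyl]-2,2-dimethyl-1,3-dioxan-5-yl}methanol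
Product: 8 5-[(E)-5-iodo-4-methylpent-4-enyl]-2,2-dimethyl-1,3-dioxane-5-carbaldehyde
Conditions: Dess–Martin periodinane, NaHCO3, CH2Cl2, 0 °C → rt
Reagents that add atoms: none
Why: Dess–Martin oxidation of the neopentyl alcohol should give the C5 aldehyde, which has no α-hydrogen and cannot enolise.

Step 6
Reactants: 8 5-[(E)-5-iodo-4-methylpent-4-enyl]-2,2-dimethyl-1,3-dioxane-5-carbaldehyde; 9 triethyl 4-phosphonocrotonate
Product: 10 ethyl (2E,4E)-5-{5-[(E)-5-iodo-4-methylpent-4-enyl]-2,2-dimethyl-1,3-dioxan-5-yl}penta-2,4-dienoate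
Conditions: 9, LiHMDS, THF, −78 °C; then 8, −78 → 0 °C
Reagents that add atoms: none
Why: The vinylogous Horner–Wadsworth–Emmons olefination reacts at the phosphorus-bearing carbon and should give the (2E,4E)-dienoate (new C5=C6, retained C7=C8), the hindered non-enolisable aldehyde favouring the E alkene.

Step 7
Reactants: 10 ethyl (2E,4E)-5-{5-[(E)-5-iodo-4-methylpent-4-enyl]-2,2-dimethyl-1,3-dioxan-5-yl}penta-2,4-dienoate
Product: 11 (2E,4E)-5-{5-[(E)-5-iodo-4-methylpent-4-enyl]-2,2-dimethyl-1,3-dioxan-5-yl}penta-2,4-dien-1-ol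
Conditions: DIBAL-H (2.5 equiv), CH2Cl2, −78 °C
Reagents that add atoms: none
Why: DIBAL-H 1,2-reduction of the dienoate should give the dienol (C17–OH) without touching the vinyl iodide, the diene or the acetonide.

Step 8
Reactants: 11 (2E,4E)-5-{5-[(E)-5-iodo-4-methylpent-4-enyl]-2,2-dimethyl-1,3-dioxan-5-yl}penta-2,4-dien-1-ol
Product: 12 tert-butyl{[(2E,4E)-5-{5-[(E)-5-iodo-4-methylpent-4-enyl]-2,2-dimethyl-1,3-dioxan-5-yl}penta-2,4-dienyl]oxy}dimethylsilane
Conditions: TBSCl, imidazole, CH2Cl2, 0 °C → rt
Reagents that add atoms: tert-butyldimethylsilyl chloride, CC(C)(C)[Si](C)(C)Cl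
Why: Standard silylation of the primary dienylic alcohol gives an ether that is weakly Lewis basic and survives organolithium, Lewis-acid, Wittig and cross-coupling conditions.

Step 9
Reactants: 12 tert-butyl{[(2E,4E)-5-{5-[(E)-5-iodo-4-methylpent-4-enyl]-2,2-dimethyl-1,3-dioxan-5-yl}penta-2,4-dienyl]oxy}dimethylsilane
Product: 14 (2E)-6-{5-[(1E,3E)-5-(tert-butyldimethylsilyloxy)penta-1,3-dienyl]-2,2-dimethyl-1,3-dioxan-5-yl}-3-methylhex-2-enal, via vinyllithium 13 (not isolated)
Conditions: t-BuLi (2.1 equiv), Et2O, −78 °C; then DMF, −78 → 0 °C; aq. NH4Cl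
Reagents that add atoms: N,N-dimethylformamide, CN(C)C=O
Why: Iodine–lithium exchange proceeds with retention of alkene geometry and formylation of the vinyllithium with DMF should give the (E)-β-methyl enal (C11), so the dienophile is unveiled in the last step before the cycloaddition and no protecting group is needed at C11.

Step 10
Reactants: 14 (2E)-6-{5-[(1E,3E)-5-(tert-butyldimethylsilyloxy)penta-1,3-dienyl]-2,2-dimethyl-1,3-dioxan-5-yl}-3-methylhex-2-enal
Product: 15 trans-fused Δ6-octalin aldehyde with C4 spiro-acetonide: C20 methyl on C10, C9 formyl (C11) cis to C20, C8 CH2OTBS cis to both (axial), H-5 trans to C20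
Conditions: (S)-B-(o-tolyl)oxazaborolidine from (S)-α,α-diphenylprolinol (20 mol %), Tf2NH (18 mol %), CH2Cl2, −40 → 0 °C
Reagents that add atoms: none
Why: Proposed new method: the boron-bound (E)-enal is attacked by the tethered E,E-diene in a concerted but asynchronous [4+2] in which C5–C10 leads at the enal β-carbon and C8–C9 follows, the closest known reaction type being the oxazaborolidinium-catalysed intramolecular Diels–Alder reaction of 2,7,9-trienals that lack the β-methyl group, so the β,β-disubstituted dienophile and the quaternary C10 are the extrapolation. Ring B closes as the new cyclohexene of the cycloaddition through both new bonds, and ring A closes in the fused type-1 mode as C5–C10 forms across the C1–C4 tether held in a chair. C9 and C10 keep the cis formyl/methyl relation of the (E)-enal, and C5 and C8 keep the cis relation of the outer diene substituents C4 and C17, both by suprafacial addition. The trans C5/C10 fusion and the cis C8/C9 relation come from the endo transition state with the formyl group under the diene, which a Lewis-acid-bound (E)-enal favours and which the chair tether with the tied-back spiro C4 accommodates. The absolute sense is set by the catalyst, whose aryl groups cover one face of the coordinated enal so that the diene reaches the Re face of C9. The step therefore needs endo over exo approach, one enal face over the other and enough reactivity at a β,β-disubstituted enal, which the cationic Lewis acid and the gem-disubstituted C4 (Thorpe–Ingold effect) are meant to supply.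

Step 11
Reactants: 15 trans-fused Δ6-octalin aldehyde
Product: 16 saturated trans-decalin aldehyde (6,7-dihydro-15)
Conditions: H2 (1 atm), 10% Pd/C, EtOAc, rt
Reagents that add atoms: none
Why: Heterogeneous catalytic hydrogenation should saturate the cis-disubstituted C6=C7 alkene, which creates no stereocentre, and leave the hindered aldehyde, silyl ether and acetonide.

Step 12
Reactants: 16 saturated trans-decalin aldehyde
Product: 17 C9-vinyl decalin (C11=C12), C8 CH2OTBS axial, acetonide retained
Conditions: Ph3PCH3Br, KHMDS, THF, 0 °C; then 16, −78 → 0 °C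
Reagents that add atoms: methyltriphenylphosphonium bromide, C[P+](c1ccccc1)(c1ccccc1)c1ccccc1.[Br-]
Why: Wittig methylenation with the small non-stabilised ylide converts the neopentyl-type C11 aldehyde into the vinyl group, addition being expected to outrun deprotonation at the shielded C9–H so that C9 is kept.

Step 13
Reactants: 17 C9-vinyl decalin; 18 3-bromofuran-2(5H)-one
Product: 20 butenolide silyl ether (C12 bonded to C13 of the 2(5H)-furanone; C8 CH2OTBS axial; acetonide), via alkylborane 19 (not isolated)
Conditions: 9-BBN, THF, 0 °C → rt; then 18, PdCl2(dppf) (10 mol %), AsPh3, Cs2CO3, DMF/H2O, rt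
Reagents that add atoms: none
Why: Anti-Markovnikov hydroboration puts boron on the terminal C12 and B-alkyl Suzuki–Miyaura coupling at the α-bromo carbon of the unsaturated lactone forms C12–C13, so the α-substituted butenolide is installed with its regiochemistry fixed by the halide.

Step 14
Reactants: 20 butenolide silyl ether
Product: 21 primary alcohol (C17–OH axial, butenolide, acetonide)
Conditions: HF·pyridine, pyridine, THF, 0 °C → rt
Reagents that add atoms: none
Why: Buffered fluoride desilylation removes the primary TBS group under conditions that are neither basic enough to affect the butenolide nor acidic enough to open the acetonide.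

Step 15
Reactants: 21 primary alcohol
Product: 22 8-epi aldehyde (C17 formyl axial, cis to C20)
Conditions: Dess–Martin periodinane, NaHCO3, CH2Cl2, 0 °C
Reagents that add atoms: none
Why: Dess–Martin oxidation is neutral and should convert the primary alcohol into the aldehyde without touching the butenolide or the acetonide.

Step 16
Reactants: 22 8-epi aldehyde
Product: 23 acetonide of the target (C17 formyl equatorial, trans to the C9 side chain)
Conditions: DBU (0.3 equiv), CH2Cl2, rt
Reagents that add atoms: none
Why: Base-mediated epimerisation through the enolate should set C8 under thermodynamic control, because the axial formyl group is syn-axial to C20 and the equatorial epimer is trans-diequatorial with the C9 chain.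

Step 17
Reactants: 23 acetonide of the target
Product: 24 (5S,8S,9R,10S)-18,19-dihydroxy-17-oxolabd-13-en-16,15-olide (target)
Conditions: 1 M aq. HCl, THF, rt
Reagents that add atoms: none
Why: Acid-catalysed acetal hydrolysis should release the C18/C19 diol, the equatorial C8 aldehyde already being the thermodynamic epimer and the butenolide being stable to dilute acid.

**Compound list**
1 | pent-4-yn-1-ol | C#CCCCO | starting material
2 | (E)-alkenylalane, O-dimethylaluminium alkoxide | C[Al](C)OCCC/C(C)=C/[Al](C)C | intermediate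
3 | (E)-5-iodo-4-methylpent-4-en-1-ol | OCCC/C(C)=C/I | intermediate
4 | triethyl methanetricarboxylate | CCOC(=O)C(C(=O)OCC)C(=O)OCC | starting material
5 | triethyl (E)-6-iodo-5-methylhex-5-ene-1,1,1-tricarboxylate | CCOC(=O)C(CCC/C(C)=C/I)(C(=O)OCC)C(=O)OCC | intermediate
6 | 2-(hydroxymethyl)-2-[(E)-5-iodo-4-methylpent-4-enyl]propane-1,3-diol | OCC(CO)(CO)CCC/C(C)=C/I | intermediate
7 | {5-[(E)-5-iodo-4-methylpent-4-enyl]-2,2-dimethyl-1,3-dioxan-5-yl}methanol | OCC1(CCC/C(C)=C/I)COC(C)(C)OC1 | intermediate
8 | 5-[(E)-5-iodo-4-methylpent-4-enyl]-2,2-dimethyl-1,3-dioxane-5-carbaldehyde | O=CC1(CCC/C(C)=C/I)COC(C)(C)OC1 | intermediate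
9 | triethyl 4-phosphonocrotonate | CCOC(=O)/C=C/CP(=O)(OCC)OCC | starting material
10 | ethyl (2E,4E)-5-{5-[(E)-5-iodo-4-methylpent-4-enyl]-2,2-dimethyl-1,3-dioxan-5-yl}penta-2,4-dienoate | CCOC(=O)/C=C/C=C/C1(CCC/C(C)=C/I)COC(C)(C)OC1 | intermediate
11 | (2E,4E)-5-{5-[(E)-5-iodo-4-methylpent-4-enyl]-2,2-dimethyl-1,3-dioxan-5-yl}penta-2,4-dien-1-ol | OC/C=C/C=C/C1(CCC/C(C)=C/I)COC(C)(C)OC1 | intermediate
12 | TBS ether of 11 | CC(C)(C)[Si](C)(C)OC/C=C/C=C/C1(CCC/C(C)=C/I)COC(C)(C)OC1 | intermediate
13 | (E)-vinyllithium from 12 | [Li]/C=C(C)/CCCC1(COC(C)(C)OC1)/C=C/C=C/CO[Si](C)(C)C(C)(C)C | intermediate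
14 | (2E)-6-{5-[(1E,3E)-5-(tert-butyldimethylsilyloxy)penta-1,3-dienyl]-2,2-dimethyl-1,3-dioxan-5-yl}-3-methylhex-2-enal (trienal) | O=C/C=C(C)/CCCC1(COC(C)(C)OC1)/C=C/C=C/CO[Si](C)(C)C(C)(C)C | intermediate
15 | trans-fused Δ6-octalin aldehyde, C4 spiro-acetonide, C9 CHO cis to C20, C8 CH2OTBS axial and cis to both | C[C@@]12CCCC3(COC(C)(C)OC3)[C@H]1C=C[C@@H](CO[Si](C)(C)C(C)(C)C)[C@H]2C=O | intermediate
16 | saturated trans-decalin aldehyde (6,7-dihydro-15) | C[C@@]12CCCC3(COC(C)(C)OC3)[C@H]1CC[C@@H](CO[Si](C)(C)C(C)(C)C)[C@H]2C=O | intermediate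
17 | C9-vinyl decalin, C8 CH2OTBS axial | C[C@@]12CCCC3(COC(C)(C)OC3)[C@H]1CC[C@@H](CO[Si](C)(C)C(C)(C)C)[C@H]2C=C | intermediate
18 | 3-bromofuran-2(5H)-one | O=C1OCC=C1Br | starting material
19 | B-(C12-alkyl)-9-borabicyclo[3.3.1]nonane from 17 | C[C@@]12CCCC3(COC(C)(C)OC3)[C@H]1CC[C@@H](CO[Si](C)(C)C(C)(C)C)[C@H]2CCB1C2CCCC1CCC2 | intermediate
20 | butenolide silyl ether (C8 CH2OTBS axial) | C[C@@]12CCCC3(COC(C)(C)OC3)[C@H]1CC[C@@H](CO[Si](C)(C)C(C)(C)C)[C@H]2CCC1=CCOC1=O | intermediate
21 | primary alcohol (C17–OH axial) | C[C@@]12CCCC3(COC(C)(C)OC3)[C@H]1CC[C@@H](CO)[C@H]2CCC1=CCOC1=O | intermediate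
22 | 8-epi aldehyde (C17 formyl axial) | C[C@@]12CCCC3(COC(C)(C)OC3)[C@H]1CC[C@@H](C=O)[C@H]2CCC1=CCOC1=O | intermediate
23 | acetonide of the target (C17 formyl equatorial) | C[C@@]12CCCC3(COC(C)(C)OC3)[C@H]1CC[C@H](C=O)[C@H]2CCC1=CCOC1=O | intermediate
24 | (5S,8S,9R,10S)-18,19-dihydroxy-17-oxolabd-13-en-16,15-olide | C[C@@]12CCCC(CO)(CO)[C@H]1CC[C@H](C=O)[C@H]2CCC1=CCOC1=O | target

**Step count:** 17 steps in total; longest linear sequence 17 steps (from pent-4-yn-1-ol).

**Steps most likely to fail**

1. Step 10. The β,β-disubstituted enal may not be activated enough to cyclise before the acetonide or the dienylic silyl ether ionises under the acidic catalyst. Discrimination between the two enal faces or between endo and exo approach may also be incomplete. Fallback: setting out from trienal 14, the cyclisation is run without chiral control (Me2AlCl, CH2Cl2, −78 → −20 °C, or toluene with BHT at 150 °C). This is established practice for decatrienes with trisubstituted carbonyl-activated dienophiles and should give the racemic trans-fused adduct F1. Reduction with NaBH4 gives the racemic primary alcohol F2. Esterification with (S)-O-methylmandelic acid (DCC, DMAP) and chromatographic separation of the two diastereomers gives the mandelate F3 of the wanted enantiomer. Methanolysis (K2CO3, MeOH) gives the enantiopure alcohol F4, and Dess–Martin oxidation returns to the route at aldehyde 15.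

2. Step 13. Base-promoted ring opening or oligomerisation of the bromobutenolide and of the coupled butenolide may compete with transmetalation, and the alkylborane may be lost by protodeboronation or β-hydride elimination. Fallback: setting out from alkene 17, borane 19 is oxidised in the flask (NaBO3·4H2O) to the C12 primary alcohol F5, which is converted into the iodide F6 (I2, PPh3, imidazole). Alkylation of the lithium enolate of 3-(phenylsulfanyl)oxolan-2-one (LDA, THF/DMPU) gives the α-sulfanyl lactone F7, and oxidation with mCPBA at −78 °C gives the sulfoxide F8. Thermal syn-elimination (toluene, reflux, CaCO3), the standard route to α-alkyl butenolides, should place the double bond in the ring and return to the route at butenolide 20.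

3. Step 16. Reversible γ-deprotonation of the butenolide by the amine base may cause double-bond migration or Michael-type oligomerisation before C8 has fully equilibrated. Fallback: setting out from alkene 17, C8 is corrected before the lactone is present. TBAF gives the alcohol F9, Dess–Martin oxidation the axial aldehyde F10, K2CO3 in MeOH the equatorial aldehyde F11, and NaBH4 the equatorial alcohol F12. Hydroboration with excess 9-BBN (the hydroxyl is carried as its borinate in the bis-boron intermediate F13) and coupling with 18 under the conditions of step 13 give the hydroxy butenolide F14. Its Dess–Martin oxidation returns to the route at aldehyde 23, so no base meets the butenolide.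

**Further compounds**
F1 | step 10 | racemic trans-fused Diels–Alder adduct (15 and its enantiomer, 1:1) | C[C@@]12CCCC3(COC(C)(C)OC3)[C@H]1C=C[C@@H](CO[Si](C)(C)C(C)(C)C)[C@H]2C=O.C[C@]12CCCC3(COC(C)(C)OC3)[C@@H]1C=C[C@H](CO[Si](C)(C)C(C)(C)C)[C@@H]2C=O
F2 | step 10 | racemic C11 primary alcohol from F1 | C[C@@]12CCCC3(COC(C)(C)OC3)[C@H]1C=C[C@@H](CO[Si](C)(C)C(C)(C)C)[C@H]2CO.C[C@]12CCCC3(COC(C)(C)OC3)[C@@H]1C=C[C@H](CO[Si](C)(C)C(C)(C)C)[C@@H]2CO
F3 | step 10 | (S)-O-methylmandelate of the alcohol with the configuration of 15 | C[C@@]12CCCC3(COC(C)(C)OC3)[C@H]1C=C[C@@H](CO[Si](C)(C)C(C)(C)C)[C@H]2COC(=O)[C@@H](OC)c1ccccc1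
F4 | step 10 | enantiopure C11 primary alcohol | C[C@@]12CCCC3(COC(C)(C)OC3)[C@H]1C=C[C@@H](CO[Si](C)(C)C(C)(C)C)[C@H]2CO
F5 | step 13 | C12 primary alcohol | C[C@@]12CCCC3(COC(C)(C)OC3)[C@H]1CC[C@@H](CO[Si](C)(C)C(C)(C)C)[C@H]2CCO
F6 | step 13 | C12 primary iodide | C[C@@]12CCCC3(COC(C)(C)OC3)[C@H]1CC[C@@H](CO[Si](C)(C)C(C)(C)C)[C@H]2CCI
F7 | step 13 | α-alkyl-α-(phenylsulfanyl)butyrolactone (mixture at C13) | C[C@@]12CCCC3(COC(C)(C)OC3)[C@H]1CC[C@@H](CO[Si](C)(C)C(C)(C)C)[C@H]2CCC1(Sc3ccccc3)CCOC1=O
F8 | step 13 | sulfoxide of F7 | C[C@@]12CCCC3(COC(C)(C)OC3)[C@H]1CC[C@@H](CO[Si](C)(C)C(C)(C)C)[C@H]2CCC1(S(=O)c3ccccc3)CCOC1=O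
F9 | step 16 | C9-vinyl decalin alcohol (C17–OH axial) | C[C@@]12CCCC3(COC(C)(C)OC3)[C@H]1CC[C@@H](CO)[C@H]2C=C
F10 | step 16 | C9-vinyl decalin aldehyde (C17 formyl axial) | C[C@@]12CCCC3(COC(C)(C)OC3)[C@H]1CC[C@@H](C=O)[C@H]2C=C
F11 | step 16 | C9-vinyl decalin aldehyde (C17 formyl equatorial) | C[C@@]12CCCC3(COC(C)(C)OC3)[C@H]1CC[C@H](C=O)[C@H]2C=C
F12 | step 16 | C9-vinyl decalin alcohol (C17–OH equatorial) | C[C@@]12CCCC3(COC(C)(C)OC3)[C@H]1CC[C@H](CO)[C@H]2C=C
F13 | step 16 | bis-boron intermediate (C12 alkylborane, C17 O-borinate) | C[C@@]12CCCC3(COC(C)(C)OC3)[C@H]1CC[C@H](COB4C5CCCC4CCC5)[C@H]2CCB1C2CCCC1CCC2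
F14 | step 16 | hydroxy butenolide (C17–OH equatorial) | C[C@@]12CCCC3(COC(C)(C)OC3)[C@H]1CC[C@H](CO)[C@H]2CCC1=CCOC1=O
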